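## Retrosynthetic overview
1. Ring numbering: C1 (methyl-bearing alkene carbon), C2, C3, C4 (isopropyl), C5 (acyloxy), C6, C7 (carbinol), C8–C10. The strategy rests on the conjugated diene C1(Me)=C2–C3=C4(iPr) of the single ten-membered carbocycle. Its E trisubstituted alkene is the footprint of a syn methylmetalation of a terminal alkyne, and it is joined to a Z alkene through the sp2–sp2 bond C2–C3.
2. Last disconnection: the C5–O acyl bond, giving the ring diol and a phenol-protected 4-hydroxybenzoyl chloride. The allylic ester is installed only after all palladium chemistry.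
3. Key disconnection: C2–C3 and C1–CH3 together, opening the ring to an acyclic Z alkenyl iodide/terminal alkyne with both hydroxyls silylated.
4. The acyclic chain is cut at C7–CH3 (chelation-controlled Grignard addition) and at C5–C6 (diisopinocampheylboron aldol of hept-6-yn-2-one with the Z β-iodoenal). The enal comes from propargyl alcohol by anti isopropylmagnesiation–iodination and oxidation.
5. Ring order: only one ring is formed, in the key step.

Key step: step 6

Assumption: the sense of induction of (+)-Ipc2BCl (a methyl ketone enolate attacking the Si face of an α-branched enal) is taken by analogy with related enals and is to be checked on the aldol product by MTPA ester analysis. The antipodal reagent is equally available.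

## Route

Step 1
Reactants: 1 propargyl alcohol; 2 isopropylmagnesium chloride
Product: 4 (2Z)-3-iodo-2-isopropylprop-2-en-1-ol, via alkenylmagnesium alkoxide 3 (not isolated)
Conditions: 2 (3 equiv), CuI (10 mol%), THF/Et2O, −10 °C to rt; then I2, −78 to 0 °C; aq. NH4Cl/Na2S2O3
Reagents that add atoms: isopropylmagnesium chloride, CC(C)[Mg]Cl; iodine, II
Why: Copper-catalysed anti-carbomagnesiation of a propargylic alkoxide puts isopropyl on the internal carbon and magnesium on the terminal carbon cis to CH2O (five-membered magnesium chelate), and iodinolysis with retention fixes the Z iodoalkene that becomes C3=C4.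

Step 2
Reactants: 4 (2Z)-3-iodo-2-isopropylprop-2-en-1-ol
Product: 5 (2Z)-3-iodo-2-isopropylprop-2-enal
Conditions: MnO2 (activated, excess), CH2Cl2, rt, dark; filtered and used at once
Reagents that add atoms: none
Why: Allylic alcohol oxidation on MnO2 is neutral and mild, so the Z geometry of the β-iodoenal should be kept as long as the aldehyde is not stored.

Step 3
Reactants: 6 hept-6-yn-2-one; 5 (2Z)-3-iodo-2-isopropylprop-2-enal
Product: 9 (1Z,3S)-3-hydroxy-1-iodo-2-isopropyldec-1-en-9-yn-5-one, via diisopinocampheylboron enolate 7 (not isolated), via boron aldolate 8 (not isolated)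
Conditions: (+)-Ipc2BCl, Et3N, Et2O, 0 °C; 5, −78 to −20 °C; H2O2, MeOH, pH 7 buffer, 0 °C
Reagents that add atoms: none
Why: In this diisopinocampheylboron-mediated methyl ketone aldol reaction the hindered chloroborane enolises 6 on the methyl side and the ligands of the (+)-reagent steer the enolate to the Si face of the enal, which sets ring C5 as S, any residual minor enantiomer being removed later by crystallisation of a solid compound (18 or 23).

Step 4
Reactants: 9 (1Z,3S)-3-hydroxy-1-iodo-2-isopropyldec-1-en-9-yn-5-one; 10 methylmagnesium bromide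
Product: 12 (1Z,3S,5S)-1-iodo-2-isopropyl-5-methyldec-1-en-9-yne-3,5-diol, via bromomagnesium chelate 11 (not isolated)
Conditions: MeMgBr (4 equiv), CH2Cl2/Et2O, −78 °C; aq. NH4Cl
Reagents that add atoms: methylmagnesium bromide, C[Mg]Br
Why: In this chelation-controlled Grignard addition (Cram-chelate type 1,3-induction) the first equivalent forms the six-membered chelate 11 with the alkenyl group equatorial and external methyl attacks axially, as hydride does in a Narasaka–Prasad reduction, giving the 1,3-syn diol and hence ring C7 as S.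

Step 5
Reactants: 12 (1Z,3S,5S)-1-iodo-2-isopropyl-5-methyldec-1-en-9-yne-3,5-diol
Product: 13 (1Z,3S,5S)-1-iodo-2-isopropyl-5-methyl-3,5-bis(triethylsilyloxy)dec-1-en-9-yne
Conditions: Et3SiOTf (3 equiv), 2,6-lutidine, CH2Cl2, −78 to 0 °C
Reagents that add atoms: triethylsilyl trifluoromethanesulfonate, CC[Si](CC)(CC)OS(=O)(=O)C(F)(F)F
Why: Silyl triflate silylation is reactive enough to cap the tertiary and the secondary hydroxyl in one operation, so the key step meets neither an acidic O–H nor an aluminium alkoxide.

Step 6
Reactants: 13 (1Z,3S,5S)-1-iodo-2-isopropyl-5-methyl-3,5-bis(triethylsilyloxy)dec-1-en-9-yne; 14 trimethylaluminium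
Product: 17 (1E,3Z,5S,7S)-4-isopropyl-1,7-dimethyl-5,7-bis(triethylsilyloxy)cyclodeca-1,3-diene, via alkenyldimethylalane 15 (not isolated), via alkenylzinc chloride 16 (not isolated)
Conditions: AlMe3 (2.5 equiv), Cp2ZrCl2 (0.3 equiv), CH2Cl2, 0 °C to rt; volatiles removed in vacuo, THF; syringe-pump addition over 12 h to Pd(PPh3)4 (10 mol%), ZnCl2 (1.5 equiv), THF, 40 °C, final ca. 1 mM; aq. NH4Cl
Reagents that add atoms: trimethylaluminium, C[Al](C)C
Why: Proposed new method: the Cp2ZrCl2/AlMe3 reagent adds methyl and aluminium syn across the terminal alkyne of 13 (methyl to the internal carbon C1, aluminium to C2) to give the E alkenylalane 15, ZnCl2 takes over the alkenyl group (16), zerovalent palladium inserts into the C3–I bond with retention, the C2–zinc terminus of the same molecule transmetalates to the divalent palladium centre, and reductive elimination forms C2–C3. The closest known reaction type is the one-pot zirconium-catalysed methylalumination/palladium- and zinc-cocatalysed alkenyl–alkenyl Negishi coupling, which is routine between two molecules, whereas ring closures of this kind have been run mainly with alkenyl-tin and alkenyl-boron partners and for larger rings. The ten-membered carbocycle, the only ring, is closed end to end by reductive elimination from an eleven-membered cis-dialkenylpalladacycle, in which the two alkenyl planes stand roughly perpendicular to the coordination plane and so already resemble the twisted diene of the product. No stereocentre is created; C5 and C7 are spectators, and the two alkene geometries are fixed before closure (E by syn addition, Z in the iodide) and carried through by stereoretentive steps. The step needs methyl at C1 rather than C2, which the terminal alkyne secures, and ring closure ahead of dimerisation and of methyl transfer from aluminium or zinc to palladium, which is served by stripping off excess AlMe3, by slow addition into a dilute catalyst solution, by the faster transfer of alkenyl than of methyl groups and by the Z geometry at C3=C4, which turns the palladium-bearing carbon back towards the chain. Both hydroxyls are silylated because an aluminium alkoxide at C7 would aggregate through Al2O2 bridges, tie two substrate molecules together and bring in further methyl donors, and because an allylic ester at C5 would ionise with zerovalent palladium.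

Step 7
Reactants: 17 (1E,3Z,5S,7S)-4-isopropyl-1,7-dimethyl-5,7-bis(triethylsilyloxy)cyclodeca-1,3-diene
Product: 18 (1E,3Z,5S,7S)-4-isopropyl-1,7-dimethylcyclodeca-1,3-diene-5,7-diol
Conditions: Bu4NF (3 equiv), THF, 0 °C to rt
Reagents that add atoms: none
Why: Fluoride-mediated desilylation removes both triethylsilyl ethers under non-ionising conditions that leave the dienyl carbinol and both stereocentres untouched.

Step 8
Reactants: 19 4-hydroxybenzoic acid
Product: 20 tert-butyldimethylsilyl 4-(tert-butyldimethylsilyloxy)benzoate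
Conditions: TBSCl (2.5 equiv), imidazole, DMF, rt
Reagents that add atoms: tert-butyldimethylsilyl chloride, CC(C)(C)[Si](C)(C)Cl
Why: Imidazole-promoted silylation converts the phenol into its silyl ether and the acid into its silyl ester in one operation.

Step 9
Reactants: 20 tert-butyldimethylsilyl 4-(tert-butyldimethylsilyloxy)benzoate
Product: 21 4-(tert-butyldimethylsilyloxy)benzoyl chloride
Conditions: (COCl)2, DMF (cat.), CH2Cl2, 0 °C to rt; concentrated and used crude
Reagents that add atoms: oxalyl chloride, O=C(Cl)C(=O)Cl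
Why: Silyl esters are turned into acid chlorides by oxalyl chloride with catalytic DMF (Vilsmeier-type activation) under neutral conditions, with no HCl to cleave the aryl silyl ether.

Step 10
Reactants: 18 (1E,3Z,5S,7S)-4-isopropyl-1,7-dimethylcyclodeca-1,3-diene-5,7-diol; 21 4-(tert-butyldimethylsilyloxy)benzoyl chloride
Product: 22 (1E,3Z,5S,7S)-7-hydroxy-4-isopropyl-1,7-dimethylcyclodeca-1,3-dien-5-yl 4-(tert-butyldimethylsilyloxy)benzoate
Conditions: Et3N, DMAP, CH2Cl2, 0 °C to rt
Reagents that add atoms: none
Why: DMAP-catalysed acylation distinguishes the secondary C5 hydroxyl from the tertiary C7 hydroxyl on steric grounds and keeps the C5 configuration because the C5–O bond is not touched.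

Step 11
Reactants: 22 (1E,3Z,5S,7S)-7-hydroxy-4-isopropyl-1,7-dimethylcyclodeca-1,3-dien-5-yl 4-(tert-butyldimethylsilyloxy)benzoate
Product: 23 (1E,3Z,5S,7S)-7-hydroxy-4-isopropyl-1,7-dimethylcyclodeca-1,3-dien-5-yl 4-hydroxybenzoate (CNP0130127.1)
Conditions: Bu4NF, AcOH (1:1), THF, 0 °C
Reagents that add atoms: none
Why: Buffered fluoride desilylation cleaves the aryl silyl ether much faster than it can touch the hindered benzoate, and the buffer guards against acyl migration and elimination.

## Compound list
1 | propargyl alcohol | C#CCO | starting material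
2 | isopropylmagnesium chloride | CC(C)[Mg]Cl | starting material
3 | chloromagnesium (2Z)-3-(chloromagnesio)-2-isopropylprop-2-en-1-olate | Cl[Mg]/C=C(/C(C)C)CO[Mg]Cl | intermediate
4 | (2Z)-3-iodo-2-isopropylprop-2-en-1-ol | I/C=C(/C(C)C)CO | intermediate
5 | (2Z)-3-iodo-2-isopropylprop-2-enal | I/C=C(/C(C)C)C=O | intermediate
6 | hept-6-yn-2-one | CC(=O)CCCC#C | starting material
7 | hept-1-en-6-yn-2-yl diisopinocampheylborinate (ligands from (+)-Ipc2BCl) | C=C(CCCC#C)OB([C@H]1C[C@H]2C[C@@H]([C@@H]1C)C2(C)C)[C@H]1C[C@H]2C[C@@H]([C@@H]1C)C2(C)C | intermediate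
8 | diisopinocampheylborinate of 9 (boron aldolate) | I/C=C(/C(C)C)[C@@H](OB([C@H]1C[C@H]2C[C@@H]([C@@H]1C)C2(C)C)[C@H]1C[C@H]2C[C@@H]([C@@H]1C)C2(C)C)CC(=O)CCCC#C | intermediate
9 | (1Z,3S)-3-hydroxy-1-iodo-2-isopropyldec-1-en-9-yn-5-one | I/C=C(/C(C)C)[C@@H](O)CC(=O)CCCC#C | intermediate
10 | methylmagnesium bromide | C[Mg]Br | starting material
11 | bromomagnesium alkoxide of 9 (six-membered chelate to the ketone) | I/C=C(/C(C)C)[C@@H](O[Mg]Br)CC(=O)CCCC#C | intermediate
12 | (1Z,3S,5S)-1-iodo-2-isopropyl-5-methyldec-1-en-9-yne-3,5-diol | I/C=C(/C(C)C)[C@@H](O)C[C@@](C)(O)CCCC#C | intermediate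
13 | (1Z,3S,5S)-1-iodo-2-isopropyl-5-methyl-3,5-bis(triethylsilyloxy)dec-1-en-9-yne | I/C=C(/C(C)C)[C@@H](O[Si](CC)(CC)CC)C[C@@](C)(O[Si](CC)(CC)CC)CCCC#C | intermediate
14 | trimethylaluminium | C[Al](C)C | starting material
15 | [(1E,6S,8S,9Z)-10-iodo-9-isopropyl-2,6-dimethyl-6,8-bis(triethylsilyloxy)deca-1,9-dien-1-yl]dimethylalane | I/C=C(/C(C)C)[C@@H](O[Si](CC)(CC)CC)C[C@@](C)(O[Si](CC)(CC)CC)CCC/C(C)=C/[Al](C)C | intermediate
16 | [(1E,6S,8S,9Z)-10-iodo-9-isopropyl-2,6-dimethyl-6,8-bis(triethylsilyloxy)deca-1,9-dien-1-yl]zinc chloride | I/C=C(/C(C)C)[C@@H](O[Si](CC)(CC)CC)C[C@@](C)(O[Si](CC)(CC)CC)CCC/C(C)=C/[Zn]Cl | intermediate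
17 | (1E,3Z,5S,7S)-4-isopropyl-1,7-dimethyl-5,7-bis(triethylsilyloxy)cyclodeca-1,3-diene | C/C1=C\C=C(\C(C)C)[C@@H](O[Si](CC)(CC)CC)C[C@@](C)(O[Si](CC)(CC)CC)CCC1 | intermediate
18 | (1E,3Z,5S,7S)-4-isopropyl-1,7-dimethylcyclodeca-1,3-diene-5,7-diol | C/C1=C\C=C(\C(C)C)[C@@H](O)C[C@@](C)(O)CCC1 | intermediate
19 | 4-hydroxybenzoic acid | O=C(O)c1ccc(O)cc1 | starting material
20 | tert-butyldimethylsilyl 4-(tert-butyldimethylsilyloxy)benzoate | CC(C)(C)[Si](C)(C)OC(=O)c1ccc(O[Si](C)(C)C(C)(C)C)cc1 | intermediate
21 | 4-(tert-butyldimethylsilyloxy)benzoyl chloride | O=C(Cl)c1ccc(O[Si](C)(C)C(C)(C)C)cc1 | intermediate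
22 | (1E,3Z,5S,7S)-7-hydroxy-4-isopropyl-1,7-dimethylcyclodeca-1,3-dien-5-yl 4-(tert-butyldimethylsilyloxy)benzoate | C/C1=C\C=C(\C(C)C)[C@@H](OC(=O)c2ccc(O[Si](C)(C)C(C)(C)C)cc2)C[C@@](C)(O)CCC1 | intermediate
23 | (1E,3Z,5S,7S)-7-hydroxy-4-isopropyl-1,7-dimethylcyclodeca-1,3-dien-5-yl 4-hydroxybenzoate | C/C1=C\C=C(\C(C)C)[C@@H](OC(=O)c2ccc(O)cc2)C[C@@](C)(O)CCC1 | target

## Step count
Total step count: 11. Longest linear sequence: 9 (steps 1–7, 10, 11).

## Steps most likely to fail

**Step 6.** Intermolecular coupling to dimers and oligomers may outrun closure of the strained medium ring. Methyl may be transferred to the alkenylpalladium iodide, or the alkenyl metal may be protonated during the long addition.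

The fallback sets out from 13 and comes back at 17. It cuts the tandem into two known reactions with a storable nucleophile.
- 13 is methylaluminated as in step 6, and alane 15 is trapped with 2-isopropoxy-4,4,5,5-tetramethyl-1,3,2-dioxaborolane to give the pinacol (E)-alkenylboronate F1.
- F1 is freed by chromatography from the regioisomer and from all methyl-metal species.
- An intramolecular Suzuki–Miyaura coupling (Pd(dppf)Cl2, Cs2CO3, THF/DMF/H2O, syringe-pump addition at high dilution) then forms the same C2–C3 bond and gives 17.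

**Step 4.** Loose chelation of the magnesium aldolate may give poor facial selectivity at the ketone.

The fallback sets out from 9 and comes back at 12. It gives up stereoselection in favour of separation on a rigid cyclic derivative.
- 9 is methylated without chelation control (MeMgBr, THF, −78 °C) to give 12 together with its epimer at the tertiary carbinol, the (1Z,3S,5R)-diol F2.
- The mixture is converted with 2,2-dimethoxypropane and pyridinium p-toluenesulfonate into the syn acetonide F3 (chair) and the anti acetonide F4 (twist-boat).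
- The two acetonides differ in shape and polarity and should separate on silica. They can be told apart by the carbon-13 shifts of the acetonide methyl groups.
- Hydrolysis of F3 (AcOH/H2O, 40 °C) returns diastereomerically pure 12.

**Step 3.** Enantioface discrimination may be incomplete with an achiral methyl ketone. Enal 5 may also isomerise from Z to E through reversible addition of amine or halide.

The fallback sets out from 5 and comes back at 12. It replaces reagent control by a covalently bound auxiliary, so that the unwanted isomer becomes a separable diastereomer.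
- A TiCl4/iPr2NEt-mediated thiazolidinethione acetate aldol addition (CH2Cl2, −78 °C) of commercial (4R)-3-acetyl-4-isopropyl-1,3-thiazolidine-2-thione to 5 gives the acetate aldol adduct F5, which is purified to a single diastereomer.
- MeNHOMe·HCl with imidazole displaces the auxiliary and gives the Weinreb amide F6.
- An excess of [5-(trimethylsilyl)pent-4-yn-1-yl]magnesium chloride F7, made from the commercial chloride and Mg, gives the C-silylated hydroxy ketone F8.
- Addition of MeMgBr as in step 4 gives the C-silylated diol F9.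
- K2CO3 in MeOH removes the alkynyl silane and gives 12.

## Further compounds
F1 | step 6 | 2-[(1E,6S,8S,9Z)-10-iodo-9-isopropyl-2,6-dimethyl-6,8-bis(triethylsilyloxy)deca-1,9-dien-1-yl]-4,4,5,5-tetramethyl-1,3,2-dioxaborolane | I/C=C(/C(C)C)[C@@H](O[Si](CC)(CC)CC)C[C@@](C)(O[Si](CC)(CC)CC)CCC/C(C)=C/B1OC(C)(C)C(C)(C)O1
F2 | step 4 | (1Z,3S,5R)-1-iodo-2-isopropyl-5-methyldec-1-en-9-yne-3,5-diol | I/C=C(/C(C)C)[C@@H](O)C[C@](C)(O)CCCC#C
F3 | step 4 | (4S,6S)-4-[(1Z)-1-iodo-3-methylbut-1-en-2-yl]-2,2,6-trimethyl-6-(pent-4-yn-1-yl)-1,3-dioxane | I/C=C(/C(C)C)[C@@H]1C[C@](C)(CCCC#C)OC(C)(C)O1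
F4 | step 4 | (4S,6R)-4-[(1Z)-1-iodo-3-methylbut-1-en-2-yl]-2,2,6-trimethyl-6-(pent-4-yn-1-yl)-1,3-dioxane | I/C=C(/C(C)C)[C@@H]1C[C@@](C)(CCCC#C)OC(C)(C)O1
F5 | step 3 | (3S,4Z)-3-hydroxy-5-iodo-4-isopropyl-1-[(4R)-4-isopropyl-2-thioxo-1,3-thiazolidin-3-yl]pent-4-en-1-one | I/C=C(/C(C)C)[C@@H](O)CC(=O)N1C(=S)SC[C@H]1C(C)C
F6 | step 3 | (3S,4Z)-3-hydroxy-5-iodo-4-isopropyl-N-methoxy-N-methylpent-4-enamide | I/C=C(/C(C)C)[C@@H](O)CC(=O)N(C)OC
F7 | step 3 | [5-(trimethylsilyl)pent-4-yn-1-yl]magnesium chloride | C[Si](C)(C)C#CCCC[Mg]Cl
F8 | step 3 | (1Z,3S)-3-hydroxy-1-iodo-2-isopropyl-10-(trimethylsilyl)dec-1-en-9-yn-5-one | I/C=C(/C(C)C)[C@@H](O)CC(=O)CCCC#C[Si](C)(C)C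
F9 | step 3 | (1Z,3S,5S)-1-iodo-2-isopropyl-5-methyl-10-(trimethylsilyl)dec-1-en-9-yne-3,5-diol | I/C=C(/C(C)C)[C@@H](O)C[C@@](C)(O)CCCC#C[Si](C)(C)C
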